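The ratio to watch here is r: substrate lost to anything but ring, over substrate that became ring. It gives the odds against ring for one molecule at the fork. The dimer step takes two substrate and the ring step one, so r should grow with the substrate concentration c. The quantity to carry is therefore r/c, which I call F, a selectivity factor; ring takes one part in one plus Fc of what is lost.

| flask | substrate | temperature | remark | time |
|---|---|---|---|---|
| gamma | 0.60 M | −10 °C | run made earlier |  |
| theta | 0.90 M | 8 °C | run made earlier |  |
| amber | 1.2 M | 20 °C |  | 80 min |
| violet | 1.2 M | −5 °C |  | 80 min |

- gamma (time / min: ring / %, substrate / %): 40.0: 4.0, 74.9; 80.0: 5.7, 63.5; 120: 8.1, 49.0; 180: 8.7, 39.3; 240: 11.1, 33.7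
- theta (time / min: ring / %, substrate / %): 8.00: 9.3, 59.1; 20.0: 14.9, 38.4; 50.0: 25.1, 24.1; 80.0: 29.6, 18.1; 90.0: 30.6, 16.3; 120: 33.2, 12.4

(each reading ± 1 percentage point)

* which flask leads in amount of ring, in percent of the substrate charged ("all alike" within 1.5 percentage points) (amber / violet / all alike)
* how much ring is there at the end, in percent of the substrate charged: amber
* how much ring is there at the end, in percent of the substrate charged: violet

The first gamma reading gives r = 5.27 at a mean c of 0.525 M, taken halfway between the charge and that reading. So at −10 °C F is 10.1 /M, the fork number. The first theta reading, reckoned the same way, gives 4.75 /M at 8 °C, lower in the warmer run. With a scatter of 1 percentage point on a ring reading of 4.0%, both are rough. My own reckoning puts ring's starting share in violet, at 1.2 M and a temperature between the two runs, between 7.62% and 14.9%.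

Two chemists part over amber. The first made the forecast and carries the fork to the new temperatures by extrapolating its rate constants: amber 40% (32% to 48%), violet 9% (7% to 11.5%), and “Amber leads clearly”. The second treats ring as a stop on the way, for among the steps under discussion ring goes on to isomer of the product and side product. As her own reckoning she keeps theta's F unchanged at 20 °C and takes c as 0.600 M, which gives amber 26.0%, and she expects amber between that and 40%.

Amber ends at 32.6% and violet at 8.94%, so amber leads.

    substrate → ring (k = 0.0840 /min, Ea = 93.0 kJ/mol)
    ring ⇌ isomer of the product (K = 0.750, k = 0.0140 /min, Ea = 101 kJ/mol, ΔH = −4.00 kJ/mol)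
    2 substrate ⇌ open dimer (K = 0.540 /M, k = 0.110 /M/min, Ea = 65.0 kJ/mol, ΔH = −82.0 kJ/mol)
    substrate + ring → side product (k = 0.0850 /M/min, Ea = 71.0 kJ/mol)
    (constants at 20 °C)

She has amber: its ring stands below the forecast, and at 80.0 min amber also holds 20.0% isomer of the product and 47.4% side product. The forecast's view has its region in violet, with 0.129% isomer of the product and 2.78% side product, where the dimer path, forward step alone, uses substrate 9.2 times as fast as the ring path at the start and 6.3 times at 18.7 min. Carried over from −10 °C, the reading F = 10.1 /M with violet's conversion of 67.7% gives 7.53% ring against 8.94%; in the repeat of violet at −20 °C, conversion of 24.9% gives 2.15%, and that flask holds 1.35%.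

All runs are calculated with constants of no real substance.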